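Late in the midnight run the target creeps from 61.3% to 68.5% of the substrate charged between 7.9 h and 15 h, so the first question is where it stops.

| flask | substrate | coupling partner | catalyst | time |
|---|---|---|---|---|
| midnight | 0.600 M | 0.900 M | 0.00600 M |  |
| spring | 1.80 M | 0.900 M | 0.00600 M |  |
| autumn | 0.600 M | 1.40 M | 0.00600 M |  |
| winter | 0.600 M | 0.900 M | 0.0180 M |  |
| dusk | 0.600 M | 0.900 M | 0.00600 M | 90 h |

| run | time / h | [target] / M |
|---|---|---|
| midnight run | 0.60 | 0.090 |
| midnight run | 1.1 | 0.124 |
| midnight run | 2.2 | 0.211 |
| midnight run | 4.1 | 0.294 |
| midnight run | 7.9 | 0.368 |
| midnight run | 15 | 0.411 |
| spring run | 0.60 | 0.206 |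
| spring run | 1.1 | 0.327 |
| spring run | 2.2 | 0.490 |
| spring run | 4.1 | 0.591 |
| spring run | 7.9 | 0.667 |
| spring run | 15 | 0.678 |
| autumn run | 0.60 | 0.119 |
| autumn run | 1.1 | 0.203 |
| autumn run | 2.2 | 0.296 |
| autumn run | 4.1 | 0.399 |
| autumn run | 7.9 | 0.471 |
| autumn run | 15 | 0.524 |
| winter run | 0.60 | 0.178 |
| winter run | 1.1 | 0.259 |
| winter run | 2.2 | 0.375 |
| winter run | 4.1 | 0.451 |
| winter run | 7.9 | 0.506 |
| winter run | 15 | 0.519 |

(readings scatter by 0.009 M)

- Overall: substrate + coupling partner -> target, with catalyst as catalyst.
- Constant volume, constant temperature.
- A reading of a species includes what of it is bound.
- "The second partner" is coupling partner.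
- An order is taken over about fifteen percent of the charge, up and down.

- apparent order in [substrate] of the starting rate, round the charge of the midnight run (the rate where two percent of its substrate have turned into target) (one fixed amount of target, the same in the runs compared)
- apparent order in [catalyst] of the starting rate, round the charge of the midnight run (the rate where two percent of its substrate have turned into target)
- target in the dusk run at 90 h, as a share of the substrate charged

Call f the target made as a fraction of the substrate charged. The last spring reading has f at 37.7%, less than the partner charge of 50.0% of the substrate, though partner is the limiting reagent there. So either partner leaves by another road or the catalyst fails, and I reckon with the first.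

Suppose partner dies at a steady rate per molecule while target forms in proportion to substrate and partner. Dividing one rate by the other removes time and leaves a rule for the end of a run: partner charged per substrate charged equals f plus b times the logarithm of substrate charged over substrate remaining.

The autumn run's last reading, taken as its end, gives b = 0.707. This b is the loss number: how fast partner is lost against how fast the substrate charged uses it.

Does it carry over? The midnight run has the substrate and catalyst charges of the autumn run, so I keep b, and the rule, solved from the charges and b without any midnight reading, puts its end at 68.5%. The last midnight reading, 68.5%, lies there, with a scatter of 1.50% of the charge. The dusk run repeats that recipe, so I expect 68.5% at 90 h.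

What do the other charges do? If the rate goes as a power of a charge and the loss of partner stays as it is, b falls by that power. The last spring reading gives b = 0.261 and the last winter reading 0.317. I read orders of 0.907 in substrate and 0.729 in catalyst, as averages over whole runs.

The forecast, which sees “the catalyst dying as the run proceeds”, gives 0.9, 0.87 and 73%, close to mine in substrate and higher than mine in catalyst and yield.

The flask gives 0.94, 0.71 and 67.7%.

    catalyst + substrate ⇌ catalyst-substrate complex (306.4 L mol⁻¹ h⁻¹, 1062 h⁻¹)
    catalyst-substrate complex + coupling partner → target + catalyst (162.4 L mol⁻¹ h⁻¹)
    coupling partner → lost reagent (0.1447 h⁻¹)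
    substrate + coupling partner → target (0.09072 L mol⁻¹ h⁻¹)

The stall comes from the step from partner to lost reagent: with that step removed, the dusk run reaches >99.9% instead of 67.7%. Put the dusk result into the rule and b comes back as 0.727. Scaled to the spring charge with the order 0.94, it becomes 0.260, and the rule, solved from that b and the spring charges, ends the spring run at 37.7%, where its last reading stands at 37.7%.

The data are simulated for an exercise; the scatter is artificial.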